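**Retrosynthetic overview**

1. The target is tangeretin lacking its 5-O-methyl group. That methyl ether lies peri to the C4 carbonyl and is removed last by chelation-directed demethylation with BCl3.
2. Tangeretin is disconnected at C8a–O1, C4a–C4 and O1–C2 into 3,4,5,6-tetramethoxybenzyne and 3-(4-methoxyphenyl)propiolic acid. Ring A comes from the aryne, ring B comes with the acid, and ring C is the only ring formed.
3. Structural feature: C4a and C8a are adjacent carbons of ring A, and C5, C6, C7 and C8 all carry oxygen. The aryne with its triple bond at C4a–C8a therefore has a methoxy group on each side and a mirror plane through the triple bond, so the orientation of addition does not matter.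
4. The aryne is released from an ortho-silylaryl triflate. This is made from 2-bromo-3,4,5,6-tetramethoxyphenol (silylation, retro-Brook rearrangement, triflation), which comes from 2,3,4,5-tetramethoxyphenol and ultimately from 1,2,3,4-tetramethoxybenzene (ortho-lithiation, borylation, oxidation).

Key step: step 5

Remark: the target has no stereocentre; 1,2,3,4-tetramethoxybenzene and 3-(4-methoxyphenyl)propiolic acid are taken as purchased materials.

**Route**

Step 1
Reactants: 1 1,2,3,4-tetramethoxybenzene
Product: 4 2,3,4,5-tetramethoxyphenol, via aryllithium 2 (not isolated), via dimethyl arylboronate 3 (not isolated)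
Conditions: n-BuLi, TMEDA, THF, 0 °C; B(OMe)3, −78 °C to rt; AcOH, 30% aq. H2O2, 0 °C to rt
Reagents that add atoms: hydrogen peroxide, OO
Why: Directed ortho-lithiation beside a methoxy group (the two ring hydrogens are equivalent), borylation of the aryllithium and peroxide-induced 1,2-migration of the aryl group from boron to oxygen should give the phenol in one flask.

Step 2
Reactants: 4 2,3,4,5-tetramethoxyphenol
Product: 5 2-bromo-3,4,5,6-tetramethoxyphenol
Conditions: NBS (1.0 equiv), CH2Cl2, −78 to 0 °C, dark
Reagents that add atoms: N-bromosuccinimide, O=C1CCC(=O)N1Br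
Why: Electrophilic aromatic bromination of a strongly activated phenol whose only unsubstituted ring carbon lies ortho to the hydroxyl group, so there is no regiochemical choice.

Step 3
Reactants: 5 2-bromo-3,4,5,6-tetramethoxyphenol
Product: 6 (2-bromo-3,4,5,6-tetramethoxyphenoxy)trimethylsilane
Conditions: HMDS, THF, reflux; concentrate, use crude
Reagents that add atoms: hexamethyldisilazane, C[Si](C)(C)N[Si](C)(C)C
Why: O-Silylation of a phenol with hexamethyldisilazane releases only ammonia, so the moisture-sensitive aryl silyl ether can be carried on after evaporation.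

Step 4
Reactants: 6 (2-bromo-3,4,5,6-tetramethoxyphenoxy)trimethylsilane
Product: 9 3,4,5,6-tetramethoxy-2-(trimethylsilyl)phenyl trifluoromethanesulfonate, via ortho-silyloxy aryllithium 7 (not isolated), via lithium ortho-silylphenoxide 8 (not isolated)
Conditions: n-BuLi, THF, −100 to −80 °C; Tf2O, −100 to −80 °C; cold aq. NaHCO3
Reagents that add atoms: trifluoromethanesulfonic anhydride, O=S(=O)(OS(=O)(=O)C(F)(F)F)C(F)(F)F
Why: Bromine–lithium exchange followed by anionic 1,3-migration of silicon from oxygen to carbon (retro-Brook rearrangement) should give the ortho-silylphenoxide, which triflic anhydride traps as the aryl triflate.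

Step 5
Reactants: 9 3,4,5,6-tetramethoxy-2-(trimethylsilyl)phenyl trifluoromethanesulfonate (1.5 equiv); 10 3-(4-methoxyphenyl)propiolic acid
Product: 13 5,6,7,8-tetramethoxy-2-(4-methoxyphenyl)chromen-4-one (tangeretin), via 3,4,5,6-tetramethoxybenzyne 11 (not isolated), via ortho-hydroxyaryl ynone 12 (not isolated)
Conditions: CsF (4 equiv), THF, 125 °C, sealed tube
Reagents that add atoms: none
Why: Fluoride attacks silicon of 9 and triflate departs to release aryne 11; the cesium carboxylate of 10 adds through oxygen to one aryne carbon (C8a–O1), and the ortho aryl anion so formed attacks the ester carbonyl through a four-membered transition state whose collapse moves the acyl group to carbon (C4a–C4) and leaves the phenoxide of ynone 12. This is the known formal insertion of arynes from silylaryl triflates into the C–O bond of carboxylic acids, which with 3-arylpropiolic acids continues to flavones; the two methoxy groups flanking the triple bond of 11 make it more electrophilic by induction, which should help the first addition. Ring C then closes by 6-endo-dig conjugate addition of the phenoxide oxygen to the β-carbon of the ynone (O1–C2), and protonation of the resulting enolate gives the pyranone. No stereocentre is formed. Regiocontrol in the aryne addition is not needed, because 11 is mirror-symmetric about its triple bond and both orientations lead to the same product. What the step does need is acyl transfer faster than protonation of the aryl anion, which hot THF with poorly soluble proton sources favours, and 6-endo over 5-exo closure, which aprotic basic conditions favour because only the 6-endo path gives a stabilised enolate.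

Step 6
Reactants: 13 tangeretin
Product: 14 5-hydroxy-6,7,8-trimethoxy-2-(4-methoxyphenyl)chromen-4-one (target)
Conditions: BCl3 (1.5 equiv), CH2Cl2, −78 to 0 °C; then H2O
Reagents that add atoms: none
Why: Chelation-directed Lewis acid ether cleavage: boron binds the C4 carbonyl oxygen and the peri 5-methoxy oxygen in a six-membered chelate, so chloride removes only that methyl group, while the 6-, 7-, 8- and 4'-methoxy groups cannot chelate and should remain.

**Compound list**

1 | 1,2,3,4-tetramethoxybenzene | COc1ccc(OC)c(OC)c1OC | starting material
2 | (2,3,4,5-tetramethoxyphenyl)lithium | [Li]c1cc(OC)c(OC)c(OC)c1OC | intermediate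
3 | dimethyl (2,3,4,5-tetramethoxyphenyl)boronate | COB(OC)c1cc(OC)c(OC)c(OC)c1OC | intermediate
4 | 2,3,4,5-tetramethoxyphenol | COc1cc(O)c(OC)c(OC)c1OC | intermediate
5 | 2-bromo-3,4,5,6-tetramethoxyphenol | COc1c(O)c(Br)c(OC)c(OC)c1OC | intermediate
6 | (2-bromo-3,4,5,6-tetramethoxyphenoxy)trimethylsilane | COc1c(O[Si](C)(C)C)c(Br)c(OC)c(OC)c1OC | intermediate
7 | [3,4,5,6-tetramethoxy-2-(trimethylsilyloxy)phenyl]lithium | [Li]c1c(O[Si](C)(C)C)c(OC)c(OC)c(OC)c1OC | intermediate
8 | lithium 3,4,5,6-tetramethoxy-2-(trimethylsilyl)phenoxide | [Li+].[O-]c1c([Si](C)(C)C)c(OC)c(OC)c(OC)c1OC | intermediate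
9 | 3,4,5,6-tetramethoxy-2-(trimethylsilyl)phenyl trifluoromethanesulfonate | COc1c(OC)c(OC)c(OS(=O)(=O)C(F)(F)F)c([Si](C)(C)C)c1OC | intermediate
10 | 3-(4-methoxyphenyl)propiolic acid | COc1ccc(C#CC(=O)O)cc1 | starting material
11 | 3,4,5,6-tetramethoxybenzyne (1,2-didehydro-3,4,5,6-tetramethoxybenzene) | COC1=C(OC)C(OC)=C(OC)C#C1 | intermediate
12 | 1-(2-hydroxy-3,4,5,6-tetramethoxyphenyl)-3-(4-methoxyphenyl)prop-2-yn-1-one | COc1ccc(C#CC(=O)c2c(O)c(OC)c(OC)c(OC)c2OC)cc1 | intermediate
13 | 5,6,7,8-tetramethoxy-2-(4-methoxyphenyl)chromen-4-one (tangeretin) | COc1ccc(-c2cc(=O)c3c(OC)c(OC)c(OC)c(OC)c3o2)cc1 | intermediate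
14 | 5-hydroxy-6,7,8-trimethoxy-2-(4-methoxyphenyl)chromen-4-one | COc1ccc(-c2cc(=O)c3c(O)c(OC)c(OC)c(OC)c3o2)cc1 | target

**Step count and risk**

Total steps: 6. Longest linear sequence: 6 steps (1 → 4 → 5 → 6 → 9 → 13 → 14); acid 10 is used as purchased.

Steps most likely to fail:

1. Step 5 (aryne insertion and ring closure). The aryl anion may be protonated before the acyl group migrates, which stops at simple O-arylation of the acid. The propiolate may also lose CO2 at 125 °C, the phenoxide may add to a second aryne, or closure may go 5-exo towards an aurone. Fallback: ring C would be built by chalcone chemistry, setting out from phenol 4. C-Acetylation at its only free ring position (Ac2O, BF3·OEt2, 70 °C, Fries-type, boron chelate hydrolysed on work-up) should give 1-(2-hydroxy-3,4,5,6-tetramethoxyphenyl)ethan-1-one F1. Claisen–Schmidt condensation with 4-methoxybenzaldehyde (KOH, EtOH, rt) should give (E)-1-(2-hydroxy-3,4,5,6-tetramethoxyphenyl)-3-(4-methoxyphenyl)prop-2-en-1-one F2. Oxidative cyclisation with catalytic iodine in DMSO at 130 °C would return to the route at tangeretin 13.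

2. Step 4 (retro-Brook rearrangement and triflation). Silyl migration may be incomplete, the aryllithium may be protonated, or the hindered phenoxide, flanked by silicon and a methoxy group, may be triflated sluggishly, so that desilylated or untriflated material results. Fallback: the silicon would be installed by carbamate-directed metalation, setting out from phenol 4. Addition to isopropyl isocyanate (catalytic Et3N, CH2Cl2, rt) should give 2,3,4,5-tetramethoxyphenyl N-(propan-2-yl)carbamate F3. In-flask N-silylation, ortho-lithiation at the single free position and C-silylation (TMSOTf, TMEDA, Et2O; n-BuLi, TMEDA, −78 °C; TMSCl; acidic work-up) should give 3,4,5,6-tetramethoxy-2-(trimethylsilyl)phenyl N-(propan-2-yl)carbamate F4. Carbamate cleavage and triflation in one flask (DBU, Et2NH, MeCN, 40 °C; then PhNTf2) would come back to the route at triflate 9.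

3. Step 2 (bromination). The very electron-rich phenol may be oxidised by NBS, through ipso attack and loss of methanol, to a methoxybenzoquinone instead of being substituted. Fallback: bromine would be introduced before the phenol oxygen, setting out from arene 1. Double bromination (Br2, CH2Cl2, 0 °C to rt) should give 1,2-dibromo-3,4,5,6-tetramethoxybenzene F5. A single bromine–magnesium exchange (iPrMgCl·LiCl, THF, −15 °C, where the ortho-bromoaryl Grignard reagent does not eliminate), borylation with B(OMe)3 and oxidation (AcOH, H2O2) would come back to the route at bromophenol 5.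

**Further compounds**

F1 | step 5 | 1-(2-hydroxy-3,4,5,6-tetramethoxyphenyl)ethan-1-one | CC(=O)c1c(O)c(OC)c(OC)c(OC)c1OC
F2 | step 5 | (E)-1-(2-hydroxy-3,4,5,6-tetramethoxyphenyl)-3-(4-methoxyphenyl)prop-2-en-1-one | COc1ccc(/C=C/C(=O)c2c(O)c(OC)c(OC)c(OC)c2OC)cc1
F3 | step 4 | 2,3,4,5-tetramethoxyphenyl N-(propan-2-yl)carbamate | CC(C)NC(=O)Oc1cc(OC)c(OC)c(OC)c1OC
F4 | step 4 | 3,4,5,6-tetramethoxy-2-(trimethylsilyl)phenyl N-(propan-2-yl)carbamate | CC(C)NC(=O)Oc1c([Si](C)(C)C)c(OC)c(OC)c(OC)c1OC
F5 | step 2 | 1,2-dibromo-3,4,5,6-tetramethoxybenzene | COc1c(Br)c(Br)c(OC)c(OC)c1OC
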